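**Retrosynthetic overview**
- The strategy rests on one feature: the target is a Z α‑oxychalcone whose enol oxygen O2 is tied to arene carbon C8a by the single methylene C1, which closes the pyran ring of the 1H‑isochromene (C3 bears the aroyl group, C4 is the vinylic CH, C4a/C8a are the fusion carbons).
- Key disconnection: C1–C8a. The bond is formed by Friedel–Crafts attack of the veratryl ring on an O2‑bound methylene oxocarbenium ion released from the methoxymethyl enol ether 8. This pyran ring is the only ring formed; both benzene rings are bought.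
- C3=C4 is disconnected by a Claisen–Schmidt condensation of the α‑(methoxymethoxy) ketone 5 with veratraldehyde 6, which sets the Z geometry.
- Ketone 5 comes from 2',4'‑dimethoxyacetophenone 1 by α‑hydroxylation and O‑methoxymethylation with MOMCl 4, which supplies C1.

Key step: step 4

Remark: the target has no stereocentre and is achiral, so "single enantiomer" is read as the single compound drawn. The only stereochemical element in the route is the Z geometry of enol ether 8, which becomes the ring bond C3=C4.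

**Step 1**
Reactants: 1 2',4'‑dimethoxyacetophenone
Product: 3 1‑(2,4‑dimethoxyphenyl)‑2‑hydroxyethan‑1‑one, via 2‑(2,4‑dimethoxyphenyl)‑2,2‑dimethoxyethan‑1‑ol 2 (not isolated)
Conditions: PhI(OAc)2 (1.1 equiv), KOH (3 equiv), MeOH, 0 °C → rt; then 2 M aq. HCl, THF, rt
Reagents that add atoms: methanol, CO (the two acetal OMe groups of 2); water, O (the carbonyl oxygen of 3)
Why: Moriarty α‑hydroxylation: the enolate is oxidised by the iodine(III) reagent in methanolic KOH and trapped as the α‑hydroxy dimethyl acetal 2, which dilute acid hydrolyses to the α‑hydroxy ketone; the ketone has only one enolisable position.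

**Step 2**
Reactants: 3 1‑(2,4‑dimethoxyphenyl)‑2‑hydroxyethan‑1‑one; 4 chloromethyl methyl ether
Product: 5 1‑(2,4‑dimethoxyphenyl)‑2‑(methoxymethoxy)ethan‑1‑one
Conditions: MOMCl, i‑Pr2NEt, CH2Cl2, 0 °C → rt
Reagents that add atoms: none
Why: Standard O‑alkylation of a primary alcohol with an α‑chloro ether (MOM protection); the hindered amine base should not enolise the ketone.

**Step 3**
Reactants: 5 1‑(2,4‑dimethoxyphenyl)‑2‑(methoxymethoxy)ethan‑1‑one; 6 veratraldehyde (3,4‑dimethoxybenzaldehyde)
Product: 8 (Z)‑1‑(2,4‑dimethoxyphenyl)‑3‑(3,4‑dimethoxyphenyl)‑2‑(methoxymethoxy)prop‑2‑en‑1‑one, via 1‑(2,4‑dimethoxyphenyl)‑3‑(3,4‑dimethoxyphenyl)‑3‑hydroxy‑2‑(methoxymethoxy)propan‑1‑one 7 (not isolated)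
Conditions: KOH, EtOH, rt (→ 50 °C if dehydration is slow)
Reagents that add atoms: none
Why: Claisen–Schmidt condensation of an α‑alkoxyacetophenone with a non‑enolisable aldehyde; reversible aldol addition and E1cB dehydration should give the isomer with the aryl group trans to the aroyl group, which is Z because the OMOM group outranks the acyl carbon. The MOM acetal and the aryl methyl ethers are stable to base.

**Step 4**
Reactants: 8 (Z)‑1‑(2,4‑dimethoxyphenyl)‑3‑(3,4‑dimethoxyphenyl)‑2‑(methoxymethoxy)prop‑2‑en‑1‑one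
Product: 10 (2,4‑dimethoxyphenyl)(6,7‑dimethoxy‑1H‑isochromen‑3‑yl)methanone, via [(Z)‑1‑(2,4‑dimethoxybenzoyl)‑2‑(3,4‑dimethoxyphenyl)ethenyl](methylidene)oxonium triflate 9 (not isolated)
Conditions: TMSOTf (0.3 equiv), 5 Å MS, CH2Cl2 (0.01 M), −40 → 0 °C; Et3N quench
Reagents that add atoms: none
Why: Proposed new method: TMSOTf silylates the methoxy oxygen of the acetal and expels it as MeOSiMe3, leaving the O2‑bound methylene oxocarbenium ion 9, whose CH2 carbon is attacked by the veratryl carbon para to the 3‑methoxy group (C1–C8a bond); loss of the arenium proton gives the 1H‑isochromene, and the TfOH released turns MeOSiMe3 back into TMSOTf and methanol, so the silyl triflate should act catalytically. The closest known reaction type is the oxa‑Pictet–Spengler‑type cyclisation of methoxymethyl ethers of 2‑arylethanols to isochromans, extended here from an alkyl to an enol oxygen; closure of a cation onto an arene across an aryl‑conjugated C=X tether is the pattern of the Pomeranz–Fritsch isoquinoline synthesis. The pyran ring closes 6‑endo‑trig with respect to the C1=O2+ bond, with the aryl ring twisting about C4–C4a so that its π face meets C1. No stereocentre is formed; the Z geometry of 8 fixed in step 3 already holds O2 and the arene cis and becomes the ring bond C3=C4. The step needs site selectivity for the arene carbon para to the 3‑OMe over the carbon flanked by the side chain and the 3‑OMe (secured by para activation and lower hindrance) and chemoselectivity over the 2,4‑dimethoxybenzoyl ring (its only free ortho carbon is meta to both methoxy groups and deactivated by the ketone), while high dilution suppresses intermolecular alkylation. Should the acetal ionise the other way, the freed methoxymethyl cation alkylates the same arene carbon and the enol oxygen then displaces methanol at that benzylic carbon, so both paths lead to 10.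

**Compound list**
1 | 2',4'‑dimethoxyacetophenone | CC(=O)c1ccc(OC)cc1OC | starting material
2 | 2‑(2,4‑dimethoxyphenyl)‑2,2‑dimethoxyethan‑1‑ol | OCC(OC)(OC)c1ccc(OC)cc1OC | intermediate
3 | 1‑(2,4‑dimethoxyphenyl)‑2‑hydroxyethan‑1‑one | OCC(=O)c1ccc(OC)cc1OC | intermediate
4 | chloromethyl methyl ether (MOMCl) | COCCl | starting material
5 | 1‑(2,4‑dimethoxyphenyl)‑2‑(methoxymethoxy)ethan‑1‑one | COCOCC(=O)c1ccc(OC)cc1OC | intermediate
6 | veratraldehyde (3,4‑dimethoxybenzaldehyde) | COc1ccc(C=O)cc1OC | starting material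
7 | 1‑(2,4‑dimethoxyphenyl)‑3‑(3,4‑dimethoxyphenyl)‑3‑hydroxy‑2‑(methoxymethoxy)propan‑1‑one (racemic, diastereomer mixture) | COCOC(C(=O)c1ccc(OC)cc1OC)C(O)c1ccc(OC)c(OC)c1 | intermediate
8 | (Z)‑1‑(2,4‑dimethoxyphenyl)‑3‑(3,4‑dimethoxyphenyl)‑2‑(methoxymethoxy)prop‑2‑en‑1‑one | COCO/C(C(=O)c1ccc(OC)cc1OC)=C\c1ccc(OC)c(OC)c1 | intermediate
9 | [(Z)‑1‑(2,4‑dimethoxybenzoyl)‑2‑(3,4‑dimethoxyphenyl)ethenyl](methylidene)oxonium triflate | C=[O+]/C(C(=O)c1ccc(OC)cc1OC)=C\c1ccc(OC)c(OC)c1.[O-]S(=O)(=O)C(F)(F)F | intermediate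
10 | (2,4‑dimethoxyphenyl)(6,7‑dimethoxy‑1H‑isochromen‑3‑yl)methanone | COc1ccc(C(=O)C2=Cc3cc(OC)c(OC)cc3CO2)c(OC)c1 | target

**Step count and risks**
Total step count: 4. Longest linear sequence: 4 steps (1 → 3 → 5 → 8 → 10).

Steps most likely to fail:

1. Step 4 (Proposed new method). The enol‑bound oxocarbenium may fail to form or be diverted before ring closure: loss of the methoxymethyl group to the enolised 1,2‑diketone, intermolecular arene alkylation, or oligomerisation. Fallback by known chemistry, setting out from 8 and returning at 10: hydrogenation of the enone C=C (H2, Pd/C, EtOAc) should give racemic 1‑(2,4‑dimethoxyphenyl)‑3‑(3,4‑dimethoxyphenyl)‑2‑(methoxymethoxy)propan‑1‑one F1. TMSOTf in CH2Cl2 at 0 °C should then effect the established oxa‑Pictet–Spengler‑type closure of this alkyl MOM ether, through [1‑(2,4‑dimethoxyphenyl)‑3‑(3,4‑dimethoxyphenyl)‑1‑oxopropan‑2‑yl](methylidene)oxonium triflate F2, to racemic (2,4‑dimethoxyphenyl)(6,7‑dimethoxy‑3,4‑dihydro‑1H‑isochromen‑3‑yl)methanone F3. Enolisation at C3 (LiHMDS, THF, −78 °C) and trapping with PhSeBr should give (2,4‑dimethoxyphenyl)[6,7‑dimethoxy‑3‑(phenylselanyl)‑3,4‑dihydro‑1H‑isochromen‑3‑yl]methanone F4. Oxidation with H2O2/pyridine in CH2Cl2 should give (2,4‑dimethoxyphenyl)[6,7‑dimethoxy‑3‑(phenylseleninyl)‑3,4‑dihydro‑1H‑isochromen‑3‑yl]methanone F5, which should undergo syn‑elimination towards the C4 hydrogens, the only β‑hydrogens present, to give 10. The stereocentre of F1 and F3 is removed in this last operation.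

2. Step 3. The aldol adduct may revert or fail to dehydrate under the equilibrating conditions, or the enone may form as an E/Z mixture. Fallback, setting out from 5 and 6 and returning at 8: directed aldol addition of the lithium enolate of 5 (LDA, THF, −78 °C) to 6 with isolation of adduct 7. Acetylation (Ac2O, Et3N, DMAP, CH2Cl2) should give 3‑(2,4‑dimethoxyphenyl)‑1‑(3,4‑dimethoxyphenyl)‑2‑(methoxymethoxy)‑3‑oxopropyl acetate F6, and E1cB elimination with DBU in toluene at 80 °C should deliver 8 as the more stable Z isomer.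

3. Step 1. Oxidation or iodination of the electron‑rich ring by the iodine(III) reagent may compete, or hydrolysis of the acetal may be incomplete. Fallback, setting out from 1 and returning at 3: α‑bromination with CuBr2 in EtOAc/CHCl3 at reflux should give 2‑bromo‑1‑(2,4‑dimethoxyphenyl)ethan‑1‑one F7, which is also an article of commerce. Displacement with sodium formate in aqueous EtOH at reflux should give 2‑(2,4‑dimethoxyphenyl)‑2‑oxoethyl formate F8, which is hydrolysed in the same flask to 3.

**Further compounds**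
F1 | step 4 | 1‑(2,4‑dimethoxyphenyl)‑3‑(3,4‑dimethoxyphenyl)‑2‑(methoxymethoxy)propan‑1‑one (racemic) | COCOC(Cc1ccc(OC)c(OC)c1)C(=O)c1ccc(OC)cc1OC
F2 | step 4 | [1‑(2,4‑dimethoxyphenyl)‑3‑(3,4‑dimethoxyphenyl)‑1‑oxopropan‑2‑yl](methylidene)oxonium triflate (racemic) | C=[O+]C(Cc1ccc(OC)c(OC)c1)C(=O)c1ccc(OC)cc1OC.[O-]S(=O)(=O)C(F)(F)F
F3 | step 4 | (2,4‑dimethoxyphenyl)(6,7‑dimethoxy‑3,4‑dihydro‑1H‑isochromen‑3‑yl)methanone (racemic) | COc1ccc(C(=O)C2Cc3cc(OC)c(OC)cc3CO2)c(OC)c1
F4 | step 4 | (2,4‑dimethoxyphenyl)[6,7‑dimethoxy‑3‑(phenylselanyl)‑3,4‑dihydro‑1H‑isochromen‑3‑yl]methanone (racemic) | COc1ccc(C(=O)C2([Se]c3ccccc3)Cc3cc(OC)c(OC)cc3CO2)c(OC)c1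
F5 | step 4 | (2,4‑dimethoxyphenyl)[6,7‑dimethoxy‑3‑(phenylseleninyl)‑3,4‑dihydro‑1H‑isochromen‑3‑yl]methanone (diastereomer mixture) | COc1ccc(C(=O)C2([Se](=O)c3ccccc3)Cc3cc(OC)c(OC)cc3CO2)c(OC)c1
F6 | step 3 | 3‑(2,4‑dimethoxyphenyl)‑1‑(3,4‑dimethoxyphenyl)‑2‑(methoxymethoxy)‑3‑oxopropyl acetate (racemic, diastereomer mixture) | COCOC(C(=O)c1ccc(OC)cc1OC)C(OC(C)=O)c1ccc(OC)c(OC)c1
F7 | step 1 | 2‑bromo‑1‑(2,4‑dimethoxyphenyl)ethan‑1‑one | BrCC(=O)c1ccc(OC)cc1OC
F8 | step 1 | 2‑(2,4‑dimethoxyphenyl)‑2‑oxoethyl formate | O=COCC(=O)c1ccc(OC)cc1OC
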